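**Plan**

- Daucane numbering is used at every stage: C1 (methyl-bearing fusion carbon), C2, C3, C4 (isopropyl carbinol), C5 (fusion CH), C6 (aroyloxy), C7, C8 (methyl), C9, C10 (tigloyloxy). Ring A is C1–C5; ring B is C1, C5–C10.
- Enabling feature: with C9 taken out, C10–C1–C5–C6–C7–C8 with the C1 and C8 methyls and the C6 and C10 oxygens is a masked, mirror-symmetric 3,5-dimethyl-para-quinone monoketal, and C2–C3–C4 with the isopropyl carbinol is a ring-opened 1-isopropylcyclopropanol.
- Retrosynthesis: cut the two ester C–O bonds, then remove C9 from ring B (C8–C9 and C9–C10, seven- to six-membered ring), then cut C1–C2 and C4–C5 of ring A back to the dienone and the cyclopropanol.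
- Forward: the six-membered ring B precursor comes from an arene by oxidative dearomatisation, ring A is annulated in one cascade, ring B is enlarged by one carbon, and the tiglate goes on last (the C6 aroyl group is carried from step 8).
- Stereochemistry: C1 from a chiral copper catalyst that desymmetrises the dienone; C5 and C4 relayed by the intramolecular aldol; C6 and C10 from hydride addition to the convex face of the cis-fused bicycle; the E alkene from tiglic acid.

Key step: step 5

Assumption: the sense of induction of the copper–carbene catalyst in step 5 cannot be predicted with certainty; the (4S,5S) ligand is written, and its (4R,5R) enantiomer is to be used, with nothing else changed, should it favour the antipodal series.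

**Route**

Step 1
Reactants: 1 4-bromo-2,6-dimethylphenol
Product: 2 5-bromo-2-methoxy-1,3-dimethylbenzene
Conditions: MeI, K2CO3, acetone, reflux
Reagents that add atoms: iodomethane, CI
Why: Williamson O-methylation, in which the phenoxide formed with carbonate attacks iodomethane in an SN2 reaction that the two ortho methyl groups slow but do not stop.

Step 2
Reactants: 2 5-bromo-2-methoxy-1,3-dimethylbenzene
Product: 3 4-methoxy-3,5-dimethylphenol
Conditions: Pd2(dba)3 (1 mol %), 2-di-tert-butylphosphino-2′,4′,6′-triisopropylbiphenyl (4 mol %), KOH, 1,4-dioxane/H2O, 100 °C; then aq. HCl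
Reagents that add atoms: potassium hydroxide, [K+].[OH-]
Why: Palladium-catalysed C–O cross-coupling of an aryl bromide with hydroxide, which should work because the bromide has no ortho substituent and the bulky electron-rich biarylphosphine promotes C–O reductive elimination from divalent palladium.

Step 3
Reactants: 3 4-methoxy-3,5-dimethylphenol
Product: 4 4,4-dimethoxy-3,5-dimethylcyclohexa-2,5-dien-1-one
Conditions: PhI(OAc)2, MeOH, 0 °C → rt
Reagents that add atoms: methanol, CO
Why: Oxidative dearomatisation of a para-methoxyphenol with a hypervalent iodine reagent, in which methanol adds to the methoxy-bearing para carbon of the oxidised ring and gives the quinone monoketal.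

Step 4
Reactants: 5 methyl 2-methylpropanoate (methyl isobutyrate)
Product: 6 1-(propan-2-yl)cyclopropan-1-ol
Conditions: EtMgBr (2.4 equiv), Ti(OiPr)4 (20 mol %), Et2O, 0 °C → rt; aq. NH4Cl
Reagents that add atoms: ethylmagnesium bromide, CC[Mg]Br
Why: Kulinkovich reaction, in which the titanacyclopropane formed from two ethyl groups adds twice to the ester carbonyl as a 1,2-dicarbanion equivalent.

Step 5
Reactants: 4 4,4-dimethoxy-3,5-dimethylcyclohexa-2,5-dien-1-one; 6 1-(propan-2-yl)cyclopropan-1-ol
Product: 9 cis-fused hydrindenone aldol (3R,3aR,7aR)-3-hydroxy-7,7-dimethoxy-6,7a-dimethyl-3-(propan-2-yl)-1,2,3,3a,7,7a-hexahydro-4H-inden-4-one, via zinc bis(homoenolate) 7 (not isolated), via zinc dienolate 8 (not isolated)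
Conditions: 6 (3.0 equiv), Et2Zn (1.5 equiv), THF/toluene, 0 °C → rt; then (CuOTf)2·C6H6 (5 mol %), (4S,5S)-4,5-diphenyl-1-(2-sulfonatophenyl)-3-(2,4,6-trimethylphenyl)-4,5-dihydro-1H-imidazol-3-ium zwitterion (12 mol %), 4 (1.0 equiv), −30 → 0 °C; aq. NH4Cl, 0 °C
Reagents that add atoms: none
Why: Proposed new method: Et2Zn turns two equivalents of 6 into a zinc alkoxide that opens with strain release (β-carbon elimination) to the β-zincio ketone 7; its alkyl group passes to the monovalent copper–carbene complex, adds to one methyl-bearing β-carbon of 4 by the usual π-complex, oxidative addition and reductive elimination course, and leaves zinc dienolate 8, whose C5 carbon then attacks the pendant isopropyl ketone. The closest known reactions are the copper-catalysed enantioselective addition of diorganozincs to 4,4-disubstituted cyclohexadienones (desymmetrisation) and to β-methyl cycloalkenones (quaternary centres with carbene ligands), copper-catalysed conjugate additions of zinc homoenolates, and conjugate addition–aldol annulations, but not their union with a cyclopropanol-derived homoenolate on a β,β-disubstituted quinone monoketal. Ring A closes by a 5-(enolexo)-exo-trig aldol (C4–C5), the C1–C2 bond having been made in the conjugate addition. C1 is set by the catalyst alone, since the dienone is achiral and its β-carbon/face pairs are enantiotopic; C5 follows because the three-atom tether reaches only the face it stands on (cis fusion), and C4 from a zinc chelate of enolate and ketone oxygens that places the hydroxyl syn to C6 and the isopropyl group on the convex face. The step needs homoenolate and not ethyl transfer (secured by the 2:1 cyclopropanol/Et2Zn ratio, which leaves no ethyl group on zinc), aldol only through C5 (the enolate is formed regiospecifically and no chlorosilane is present, so it stays a zinc enolate), and a single addition (the product enone is more hindered and no longer cross-conjugated); congestion at the β-carbon next to the ketal carbon is the main uncertainty, and cold work-up avoids retro-aldol and dehydration.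

Step 6
Reactants: 9 cis-fused hydrindenone aldol
Product: 11 hydroxy enone (1R,3aR,7R,7aS)-1,7-dihydroxy-3a,5-dimethyl-1-(propan-2-yl)-1,2,3,3a,7,7a-hexahydro-4H-inden-4-one, via ketal allylic alcohol 10 (not isolated)
Conditions: NaBH4, CeCl3·7H2O, MeOH, −78 °C; then 1 M aq. HCl, THF, 0 °C → rt
Reagents that add atoms: water, O
Why: Luche 1,2-reduction followed by mild acid hydrolysis of the allylic dimethyl ketal; hydride should enter on the convex face (that of H5 and the C1 methyl) because the other face is screened by the pseudo-axial C2 of ring A and the C4 carbinol, which puts the new C6 hydroxyl cis to C4 (6R) and ends the retro-aldol risk.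

Step 7
Reactants: 12 4-hydroxybenzoic acid
Product: 14 4-{[tri(propan-2-yl)silyl]oxy}benzoic acid, via silyl ester silyl ether 13 (not isolated)
Conditions: TIPSCl (2.2 equiv), imidazole, DMF, rt; then K2CO3, MeOH/THF/H2O, rt; aq. HCl to pH 3
Reagents that add atoms: chlorotri(propan-2-yl)silane, CC(C)[Si](Cl)(C(C)C)C(C)C
Why: Silylation of both acidic sites followed by selective solvolysis of the silyl ester, which is far more labile to carbonate in aqueous methanol than the hindered aryl silyl ether.

Step 8
Reactants: 11 hydroxy enone; 14 4-{[tri(propan-2-yl)silyl]oxy}benzoic acid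
Product: 16 C6 4-{[tri(propan-2-yl)silyl]oxy}benzoate of 11, via aroyl mixed anhydride 15 (not isolated)
Conditions: 14, 2,4,6-trichlorobenzoyl chloride, Et3N, toluene, rt; then 11, DMAP, rt
Reagents that add atoms: none
Why: Yamaguchi esterification through mixed anhydride 15 and DMAP acyl transfer, in which only the secondary C6 hydroxyl reacts (the tertiary C4 hydroxyl is too hindered) and C6 keeps its configuration because its C–O bond is not touched.

Step 9
Reactants: 16 C6 aroyl ester enone
Product: 17 dimethyl(phenyl)silyl enol ether (C10–O–Si, C8=C10 double bond, C7 now CH2)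
Conditions: [(Ph3P)CuH]6 (5 mol %), PhMe2SiH (1.5 equiv), toluene, rt
Reagents that add atoms: dimethyl(phenyl)silane, C[SiH](C)c1ccccc1
Why: Copper hydride-catalysed conjugate reduction with silyl trapping (1,4-hydrosilylation), in which hydride adds to C7 and σ-bond metathesis of the copper enolate with the silane gives the only enol ether this ketone can form (C1 is quaternary); the C6 ester is not β to the metal-bearing carbon and cannot be eliminated, and the congested tertiary C4 hydroxyl is not expected to be silylated.

Step 10
Reactants: 17 dimethyl(phenyl)silyl enol ether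
Product: 18 siloxycyclopropane (CH2, the future C9, bridging C8 and C10)
Conditions: Et2Zn (6 equiv), CH2I2 (12 equiv), CH2Cl2, 0 °C → rt; aq. NH4Cl
Reagents that add atoms: diiodomethane, ICI
Why: Simmons–Smith cyclopropanation in the Furukawa variant on the electron-rich enol ether, the only alkene in the molecule; one equivalent of Et2Zn is spent on the C4 hydroxyl, and the face of attack is immaterial because both new stereocentres (C8, C10) are erased in step 11.

Step 11
Reactants: 18 siloxycyclopropane
Product: 20 hydroazulenone (1R,4R,5S,6R)-4-hydroxy-10-oxodauc-8-en-6-yl 4-{[tri(propan-2-yl)silyl]oxy}benzoate, via β-chloro ketone 19 (not isolated)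
Conditions: FeCl3 (2.5 equiv), DMF, 0 °C → rt; then NaOAc, MeOH, rt
Reagents that add atoms: none
Why: FeCl3-mediated oxidative ring expansion of a siloxycyclopropane followed by dehydrochlorination: one-electron oxidation by trivalent iron should cleave the internal C8–C10 bond to the ketone and the tertiary C8 radical, which takes chlorine from FeCl3, and acetate then removes HCl through the only enolisable position (C9) to give the conjugated C8=C9 enone, at room temperature so that the C6 ester is not lost by vinylogous elimination.

Step 12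
Reactants: 20 hydroazulenone
Product: 21 allylic alcohol (1R,4R,5S,6R,10S)-4,10-dihydroxydauc-8-en-6-yl 4-{[tri(propan-2-yl)silyl]oxy}benzoate
Conditions: NaBH4, CeCl3·7H2O, MeOH, −78 → −20 °C; aq. NH4Cl
Reagents that add atoms: none
Why: Luche 1,2-reduction of the enone, in which hydride should again add from the convex face, anti to ring A and to the C4 hydroxyl that lies over the concave face, giving the C10 hydroxyl cis to C2 and trans to the C1 methyl (10S).

Step 13
Reactants: 21 allylic alcohol; 22 (E)-2-methylbut-2-enoic acid (tiglic acid)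
Product: 24 silyl-protected diester (1R,4R,5S,6R,10S)-4-hydroxy-10-[(E)-2-methylbut-2-enoyloxy]dauc-8-en-6-yl 4-{[tri(propan-2-yl)silyl]oxy}benzoate, via tigloyl mixed anhydride 23 (not isolated)
Conditions: 22, 2,4,6-trichlorobenzoyl chloride, Et3N, toluene, rt; then 21, DMAP, 60 °C
Reagents that add atoms: none
Why: Yamaguchi esterification, chosen because the C10 hydroxyl is flanked by the quaternary C1; acylation at oxygen retains the C10 configuration, the tertiary C4 hydroxyl stays free, and the E tiglate is the stable geometric isomer under DMAP.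

Step 14
Reactants: 24 silyl-protected diester
Product: 25 target, (3R,3aS,4R,8S,8aR)-3-hydroxy-6,8a-dimethyl-8-{[(2E)-2-methylbut-2-enoyl]oxy}-3-(propan-2-yl)-1,2,3,3a,4,5,8,8a-octahydroazulen-4-yl 4-hydroxybenzoate
Conditions: Bu4NF, AcOH (1:1), THF, 0 °C
Reagents that add atoms: none
Why: Fluoride cleavage of the aryl silyl ether, the most labile silicon–oxygen bond because a 4-acylphenoxide leaves, with acetic acid buffering the phenoxide so that neither ester migrates or is cleaved.

**Compound list**

1 | 4-bromo-2,6-dimethylphenol | Cc1cc(Br)cc(C)c1O | starting material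
2 | 5-bromo-2-methoxy-1,3-dimethylbenzene | COc1c(C)cc(Br)cc1C | intermediate
3 | 4-methoxy-3,5-dimethylphenol | COc1c(C)cc(O)cc1C | intermediate
4 | 4,4-dimethoxy-3,5-dimethylcyclohexa-2,5-dien-1-one | COC1(OC)C(C)=CC(=O)C=C1C | intermediate
5 | methyl 2-methylpropanoate (methyl isobutyrate) | COC(=O)C(C)C | starting material
6 | 1-(propan-2-yl)cyclopropan-1-ol | CC(C)C1(O)CC1 | intermediate
7 | bis(4-methyl-3-oxopentyl)zinc, the zinc bis(homoenolate), not isolated | CC(C)C(=O)CC[Zn]CCC(=O)C(C)C | intermediate
8 | zinc dienolate, (4-methyl-3-oxopentyl)zinc (3R)-4,4-dimethoxy-3,5-dimethyl-3-(4-methyl-3-oxopentyl)cyclohexa-1,5-dien-1-olate, not isolated | COC1(OC)C(C)=CC(O[Zn]CCC(=O)C(C)C)=C[C@@]1(C)CCC(=O)C(C)C | intermediate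
9 | (3R,3aR,7aR)-3-hydroxy-7,7-dimethoxy-6,7a-dimethyl-3-(propan-2-yl)-1,2,3,3a,7,7a-hexahydro-4H-inden-4-one; daucane locants 1R,4R,5R; H5 cis to the C1 methyl, 4-OH cis to C6 | COC1(OC)C(C)=CC(=O)[C@@H]2[C@@]1(C)CC[C@@]2(O)C(C)C | intermediate
10 | ketal allylic alcohol, 9 with the C6 carbonyl reduced to CH–OH cis to C4 (1R,4R,5S,6R), not isolated | COC1(OC)C(C)=C[C@@H](O)[C@@H]2[C@@]1(C)CC[C@@]2(O)C(C)C | intermediate
11 | (1R,3aR,7R,7aS)-1,7-dihydroxy-3a,5-dimethyl-1-(propan-2-yl)-1,2,3,3a,7,7a-hexahydro-4H-inden-4-one; daucane locants 1R,4R,5S,6R with C10 ketone and C7=C8 | O=C1C(C)=C[C@@H](O)[C@@H]2[C@@]1(C)CC[C@@]2(O)C(C)C | intermediate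
12 | 4-hydroxybenzoic acid | O=C(O)c1ccc(O)cc1 | starting material
13 | tri(propan-2-yl)silyl 4-{[tri(propan-2-yl)silyl]oxy}benzoate, not isolated | CC(C)[Si](OC(=O)c1ccc(O[Si](C(C)C)(C(C)C)C(C)C)cc1)(C(C)C)C(C)C | intermediate
14 | 4-{[tri(propan-2-yl)silyl]oxy}benzoic acid | CC(C)[Si](Oc1ccc(cc1)C(=O)O)(C(C)C)C(C)C | intermediate
15 | 4-{[tri(propan-2-yl)silyl]oxy}benzoic 2,4,6-trichlorobenzoic anhydride, not isolated | CC(C)[Si](Oc1ccc(cc1)C(=O)OC(=O)c2c(Cl)cc(Cl)cc2Cl)(C(C)C)C(C)C | intermediate
16 | C6 4-{[tri(propan-2-yl)silyl]oxy}benzoate of 11 (1R,4R,5S,6R; C10 ketone, C7=C8, free 4-OH) | O=C1C(C)=C[C@@H](OC(=O)c3ccc(O[Si](C(C)C)(C(C)C)C(C)C)cc3)[C@@H]2[C@@]1(C)CC[C@@]2(O)C(C)C | intermediate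
17 | dimethyl(phenyl)silyl enol ether of the 7,8-dihydro ketone from 16 (C10–O–SiMe2Ph, C8=C10, C7 CH2; 1R,4R,5S,6R) | C[Si](C)(c1ccccc1)OC1=C(C)C[C@@H](OC(=O)c3ccc(O[Si](C(C)C)(C(C)C)C(C)C)cc3)[C@@H]2[C@@]1(C)CC[C@@]2(O)C(C)C | intermediate
18 | siloxycyclopropane, CH2 (future C9) bridging C8 and C10 of 17; configuration at C8 and C10 not defined and erased in step 11 | C[Si](C)(c1ccccc1)OC14CC4(C)C[C@@H](OC(=O)c3ccc(O[Si](C(C)C)(C(C)C)C(C)C)cc3)[C@@H]2[C@@]1(C)CC[C@@]2(O)C(C)C | intermediate
19 | β-chloro ketone, ring-expanded cycloheptanone with C10 ketone, C9 CH2 and C8(Cl)(CH3) of undefined configuration, not isolated | O=C1CC(C)(Cl)C[C@@H](OC(=O)c3ccc(O[Si](C(C)C)(C(C)C)C(C)C)cc3)[C@@H]2[C@@]1(C)CC[C@@]2(O)C(C)C | intermediate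
20 | (1R,4R,5S,6R)-4-hydroxy-10-oxodauc-8-en-6-yl 4-{[tri(propan-2-yl)silyl]oxy}benzoate (cis-fused) | O=C1C=C(C)C[C@@H](OC(=O)c3ccc(O[Si](C(C)C)(C(C)C)C(C)C)cc3)[C@@H]2[C@@]1(C)CC[C@@]2(O)C(C)C | intermediate
21 | (1R,4R,5S,6R,10S)-4,10-dihydroxydauc-8-en-6-yl 4-{[tri(propan-2-yl)silyl]oxy}benzoate; 10-OH cis to C2, trans to the C1 methyl | O[C@H]1C=C(C)C[C@@H](OC(=O)c3ccc(O[Si](C(C)C)(C(C)C)C(C)C)cc3)[C@@H]2[C@@]1(C)CC[C@@]2(O)C(C)C | intermediate
22 | (E)-2-methylbut-2-enoic acid (tiglic acid) | C/C=C(\C)C(=O)O | starting material
23 | (E)-2-methylbut-2-enoic 2,4,6-trichlorobenzoic anhydride, not isolated | C/C=C(\C)C(=O)OC(=O)c1c(Cl)cc(Cl)cc1Cl | intermediate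
24 | (1R,4R,5S,6R,10S)-4-hydroxy-10-[(E)-2-methylbut-2-enoyloxy]dauc-8-en-6-yl 4-{[tri(propan-2-yl)silyl]oxy}benzoate | C/C=C(\C)C(=O)O[C@H]1C=C(C)C[C@@H](OC(=O)c3ccc(O[Si](C(C)C)(C(C)C)C(C)C)cc3)[C@@H]2[C@@]1(C)CC[C@@]2(O)C(C)C | intermediate
25 | (3R,3aS,4R,8S,8aR)-3-hydroxy-6,8a-dimethyl-8-{[(2E)-2-methylbut-2-enoyl]oxy}-3-(propan-2-yl)-1,2,3,3a,4,5,8,8a-octahydroazulen-4-yl 4-hydroxybenzoate; daucane locants 1R,4R,5S,6R,10S | C/C=C(\C)C(=O)O[C@H]1C=C(C)C[C@@H](OC(=O)c2ccc(O)cc2)[C@@H]2[C@@]1(C)CC[C@@]2(O)C(C)C | target

**Step count and risks**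

Total step count: 14. Longest linear sequence: 12 steps (steps 1–3, 5, 6 and 8–14, from 4-bromo-2,6-dimethylphenol).

Step 5 (proposed new method). What may go wrong: the copper-bound homoenolate may not add to a β-carbon that carries a methyl group and sits next to the ketal carbon, the catalyst may discriminate the β-carbon/face pairs poorly, or the zinc enolate may be protonated before it closes ring A. The fallback uses known reactions only, sets out from 4 and comes back at 11. Compound 4 is transketalised with (2R,3R)-butane-2,3-diol (BF3·OEt2 cat., DME, rt) to the C2-symmetric spiroketal dienone F1, whose tied-back dioxolane crowds the β-carbons less and makes the two β-carbons of one face diastereotopic. Zinc homoenolate 7 is then added in the chlorosilane-accelerated, copper-mediated manner (CuBr·SMe2, TMSCl, DMPU, THF, −20 °C → rt), the known forcing protocol for zinc homoenolates and hindered enones, to give the trimethylsilyl enol ether F2. Fluoride (Bu4NF, THF, −78 → −40 °C) frees the regiodefined enolate, which closes ring A in a reversible aldol that should settle on the same C4 epimer (isopropyl on the convex face, hydroxyl hydrogen-bonded to the C6 carbonyl) and give the aldol spiroketal F3. The auxiliary turns the enantiomer problem into a separation of diastereomers, to be done by chromatography at this stage whatever the selectivity of the addition. F3 is then taken through the conditions of step 6 (the dioxolane is hydrolysed at rt), which release the diol and give 11.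

Step 10. What may go wrong: the zinc carbenoid may be too bulky to reach the tetrasubstituted enol ether double bond beside the quaternary C1, or zinc iodide may cleave the enol ether before cyclopropanation. The fallback sets out from 17 and comes back at 20, so it also bypasses step 11. Free dibromocarbene, much smaller than the zinc carbenoid, is generated without base from PhHgCBr3 (benzene, 80 °C). The dibromocyclopropane adduct should open in the flask with loss of the silyl bromide (the known ring expansion of dihalocarbene adducts of silyl enol ethers) to the 9-bromo enone F4. Pd(PPh3)4-catalysed reduction with Bu3SnH (1.05 equiv, THF, rt) then removes the vinylic bromine and gives 20.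

Step 12. What may go wrong: poor facial selectivity of hydride addition, because the seven-membered ring is flexible and the C1 methyl stands on the convex face next to the carbonyl. The fallback sets out from 20 and comes back at 21 and replaces substrate control by reagent control. It is a Corey–Bakshi–Shibata reduction with (R)-1-methyl-3,3-diphenyltetrahydro-1H,3H-pyrrolo[1,2-c][1,3,2]oxazaborole and catecholborane (toluene, −78 °C). With the fully substituted C1 flank acting as the large group, this antipode should deliver hydride to the face that gives the (10S) alcohol. No new compound is passed (entry F0).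

**Further compounds**

F1 | step 5 | (2R,3R)-2,3,6,10-tetramethyl-1,4-dioxaspiro[4.5]deca-6,9-dien-8-one | C[C@H]1OC2(O[C@@H]1C)C(C)=CC(=O)C=C2C
F2 | step 5 | trimethylsilyl enol ether of the conjugate adduct, (1R) at the new quaternary carbon, (2R,3R)-butanediol ketal at C10 | C[C@H]1OC2(O[C@@H]1C)C(C)=CC(O[Si](C)(C)C)=C[C@@]2(C)CCC(=O)C(C)C
F3 | step 5 | aldol spiroketal, the (2R,3R)-butane-2,3-diol ketal analogue of 9 (1R,4R,5R) | C[C@H]1OC2(O[C@@H]1C)C(C)=CC(=O)[C@@H]3[C@@]2(C)CC[C@@]3(O)C(C)C
F4 | step 10 | 9-bromo enone, (1R,4R,5S,6R)-9-bromo-4-hydroxy-10-oxodauc-8-en-6-yl 4-{[tri(propan-2-yl)silyl]oxy}benzoate | O=C1C(Br)=C(C)C[C@@H](OC(=O)c3ccc(O[Si](C(C)C)(C(C)C)C(C)C)cc3)[C@@H]2[C@@]1(C)CC[C@@]2(O)C(C)C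
F0 | step 12 | none | none
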